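**Retrosynthetic overview**
- Last come a global deprotection and a Steglich esterification of the C2 alcohol of a protected decalin hydroxy-acrylate. The acid partner is the (S)-acetonide acid, made in two steps from (R)-glyceraldehyde acetonide.
- Ring A is closed late by ring-closing metathesis of a vinyl group with a 1,1-disubstituted alkene. The C2 alcohol comes from a Luche reduction.
- Key step: ring B arises by a one-carbon ring expansion (semipinacol 1,2-shift) of a 1-allenylcyclopentanol. The same operation installs the complete acrylate ester.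
- The cyclopentane gets its trans-vicinal side chains by vinyl conjugate addition anti to the silyloxy group, then a Mukaiyama–Michael addition. Both ketones are then methylenated at once.
- Order of rings: cyclopentane (bought), then ring B (expansion), then ring A (metathesis).

Atom labels C1–C8a are the octahydronaphthalene locants of the target: C1 carries the acrylic acid, C2 the ester oxygen, C4 the exocyclic methylene and C7 the CH2OH.
Assumption: the silyl-protected (S)-hydroxycyclopentenone and (R)-glyceraldehyde acetonide are bought enantiopure as such.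

**Step 1**
Reactants: 1 but-3-ene-1,2-diol (racemic)
Product: 2 1-[(tert-butyldiphenylsilyl)oxy]but-3-en-2-ol (racemic)
Conditions: TBDPSCl (1.0 equiv), imidazole, CH2Cl2, 0 °C
Reagents that add atoms: tert-butyl(chloro)diphenylsilane, CC(C)(C)[Si](Cl)(c1ccccc1)c1ccccc1
Why: Silyl ether formation in which the bulky chlorosilane reacts only at the primary hydroxyl; the racemic carbinol centre is erased in the next step.

**Step 2**
Reactants: 2 1-[(tert-butyldiphenylsilyl)oxy]but-3-en-2-ol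
Product: 3 1-[(tert-butyldiphenylsilyl)oxy]but-3-en-2-one
Conditions: Dess–Martin periodinane, CH2Cl2, 0 °C
Reagents that add atoms: none
Why: Dess–Martin oxidation of the secondary allylic alcohol gives the vinyl ketone under mild conditions that do not trigger its polymerisation.

**Step 3**
Reactants: 4 (S)-4-[(tert-butyldimethylsilyl)oxy]cyclopent-2-en-1-one
Product: 5 (3S,4S)-4-[(tert-butyldimethylsilyl)oxy]-3-ethenyl-1-[(trimethylsilyl)oxy]cyclopent-1-ene
Conditions: vinylMgBr (1.3 equiv), CuBr·SMe2 (10 mol %), TMSCl, DMPU, THF, −78 °C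
Reagents that add atoms: vinylmagnesium bromide, C=C[Mg]Br; chlorotrimethylsilane, C[Si](C)(C)Cl
Why: Copper-catalysed, TMSCl-accelerated conjugate addition of the vinyl Grignard reagent occurs anti to the ring silyloxy group (this sets C8a) and the enolate is caught regiospecifically as its silyl enol ether.

**Step 4**
Reactants: 5 (3S,4S)-4-[(tert-butyldimethylsilyl)oxy]-3-ethenyl-1-[(trimethylsilyl)oxy]cyclopent-1-ene; 3 1-[(tert-butyldiphenylsilyl)oxy]but-3-en-2-one
Product: 6 (2S,3S,4S)-4-[(tert-butyldimethylsilyl)oxy]-2-{4-[(tert-butyldiphenylsilyl)oxy]-3-oxobutyl}-3-ethenylcyclopentan-1-one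
Conditions: TiCl4 (1.0 equiv), CH2Cl2, −78 °C; aq. NaHCO3 work-up
Reagents that add atoms: none
Why: Mukaiyama–Michael addition to the TiCl4-activated vinyl ketone forms the C4a–C5 bond anti to the neighbouring vinyl group, and the trans-2,3-disubstituted cyclopentanone is also the thermodynamic epimer (this sets C4a).

**Step 5**
Reactants: 6 (2S,3S,4S)-4-[(tert-butyldimethylsilyl)oxy]-2-{4-[(tert-butyldiphenylsilyl)oxy]-3-oxobutyl}-3-ethenylcyclopentan-1-one
Product: 7 tert-butyl{[(1S,2S,3S)-3-(3-{[(tert-butyldiphenylsilyl)oxy]methyl}but-3-en-1-yl)-2-ethenyl-4-methylidenecyclopentyl]oxy}dimethylsilane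
Conditions: Zn, CH2Br2, TiCl4 (excess), THF–CH2Cl2, 0 °C to rt
Reagents that add atoms: dibromomethane, BrCBr
Why: Lombardo methylenation converts both ketones at once with a non-basic zinc–titanium methylene reagent, so the α-stereocentre is not epimerised and the β-silyloxy group is not eliminated.

**Step 6**
Reactants: 7 tert-butyl{[(1S,2S,3S)-3-(3-{[(tert-butyldiphenylsilyl)oxy]methyl}but-3-en-1-yl)-2-ethenyl-4-methylidenecyclopentyl]oxy}dimethylsilane
Product: 8 (1S,2S,3S)-3-(3-{[(tert-butyldiphenylsilyl)oxy]methyl}but-3-en-1-yl)-2-ethenyl-4-methylidenecyclopentan-1-ol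
Conditions: HF·pyridine, pyridine, THF, 0 °C
Reagents that add atoms: none
Why: Selective desilylation, because buffered HF·pyridine cleaves the secondary TBS ether much faster than the bulkier primary TBDPS ether.

**Step 7**
Reactants: 8 (1S,2S,3S)-3-(3-{[(tert-butyldiphenylsilyl)oxy]methyl}but-3-en-1-yl)-2-ethenyl-4-methylidenecyclopentan-1-ol
Product: 9 (2S,3S)-3-(3-{[(tert-butyldiphenylsilyl)oxy]methyl}but-3-en-1-yl)-2-ethenyl-4-methylidenecyclopentan-1-one
Conditions: Dess–Martin periodinane, NaHCO3, CH2Cl2, 0 °C; used at once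
Reagents that add atoms: none
Why: Buffered Dess–Martin oxidation works without free acid or base, so neither alkene moves into conjugation and the α-vinyl centre keeps its favoured trans configuration.

**Step 8**
Reactants: 9 (2S,3S)-3-(3-{[(tert-butyldiphenylsilyl)oxy]methyl}but-3-en-1-yl)-2-ethenyl-4-methylidenecyclopentan-1-one; 10 3-methoxyprop-1-yne
Product: 13 (1R,2S,3S)-3-(3-{[(tert-butyldiphenylsilyl)oxy]methyl}but-3-en-1-yl)-2-ethenyl-1-(3-methoxyprop-1-yn-1-yl)-4-methylidenecyclopentan-1-ol, via lithium acetylide 11 (not isolated), via dichlorocerium acetylide 12 (not isolated)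
Conditions: 10, n-BuLi, THF, −78 °C; anhydrous CeCl3; then 9, −78 °C; aq. NH4Cl
Reagents that add atoms: none
Why: 1,2-Addition of the weakly basic organocerium acetylide outruns enolisation and comes in anti to the α-vinyl group; the carbinol configuration is of no consequence because this carbon becomes the ketone carbon again in step 10.

**Step 9**
Reactants: 13 (1R,2S,3S)-3-(3-{[(tert-butyldiphenylsilyl)oxy]methyl}but-3-en-1-yl)-2-ethenyl-1-(3-methoxyprop-1-yn-1-yl)-4-methylidenecyclopentan-1-ol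
Product: 14 (1R,2S,3S)-3-(3-{[(tert-butyldiphenylsilyl)oxy]methyl}but-3-en-1-yl)-2-ethenyl-4-methylidene-1-(propa-1,2-dien-1-yl)cyclopentan-1-ol
Conditions: LiAlH4, Et2O, reflux
Reagents that add atoms: none
Why: Alkoxide-directed hydroalumination of the alkyne followed by 1,2-elimination of aluminium methoxide (SN2′-type reduction of a 4-alkoxybut-2-yn-1-ol) gives the terminal allenyl carbinol and touches no stereocentre.

**Step 10 (key step)**
Reactants: 14 (1R,2S,3S)-3-(3-{[(tert-butyldiphenylsilyl)oxy]methyl}but-3-en-1-yl)-2-ethenyl-4-methylidene-1-(propa-1,2-dien-1-yl)cyclopentan-1-ol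
Product: 15 2-(trimethylsilyl)ethyl 2-[(1S,2S,3S)-3-(3-{[(tert-butyldiphenylsilyl)oxy]methyl}but-3-en-1-yl)-2-ethenyl-4-methylidene-6-oxocyclohexyl]prop-2-enoate
Conditions: Pd2(dba)3·CHCl3 (2.5 mol %), P(2-furyl)3 (10 mol %), ClCO2CH2CH2SiMe3 (1.5 equiv), NaHCO3, THF, 50 °C
Reagents that add atoms: 2-(trimethylsilyl)ethyl chloroformate, C[Si](C)(C)CCOC(=O)Cl
Why: Proposed new method: oxidative addition of the chloroformate to zerovalent palladium gives an alkoxycarbonyl–palladium chloride that carbopalladates the allene at its central carbon; the resulting 2-(alkoxycarbonyl)-π-allyl complex next to the tertiary carbinol collapses by an anti-periplanar semipinacol 1,2-shift of the more substituted, allylic ring carbon C8a (retention at C8a), which turns the cyclopentanol into the cyclohexanone of ring B, forms the C1–C8a bond and releases zerovalent palladium and HCl; the other exits (allyl chloride, spiro vinyl-oxirane) are themselves π-allyl precursors and feed back, so only the C–C shift is irreversible, and the new α-centre C1 settles equatorial by enolisation; the closest known reaction types are the palladium-catalysed, aryl-halide-triggered ring expansion of allenylcyclobutanols and the palladium-catalysed addition of chloroformates across allenes.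

**Step 11**
Reactants: 15 2-(trimethylsilyl)ethyl 2-[(1S,2S,3S)-3-(3-{[(tert-butyldiphenylsilyl)oxy]methyl}but-3-en-1-yl)-2-ethenyl-4-methylidene-6-oxocyclohexyl]prop-2-enoate
Product: 16 2-(trimethylsilyl)ethyl 2-[(1S,2S,3S,6R)-3-(3-{[(tert-butyldiphenylsilyl)oxy]methyl}but-3-en-1-yl)-2-ethenyl-6-hydroxy-4-methylidenecyclohexyl]prop-2-enoate
Conditions: NaBH4, CeCl3·7H2O, MeOH, −78 °C
Reagents that add atoms: none
Why: Luche reduction, in which hydride attacks axially on the chair that has all three ring substituents equatorial and gives the equatorial alcohol trans to C1 (this sets C2), while CeCl3 suppresses conjugate reduction and the low temperature prevents lactonisation.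

**Step 12**
Reactants: 16 2-(trimethylsilyl)ethyl 2-[(1S,2S,3S,6R)-3-(3-{[(tert-butyldiphenylsilyl)oxy]methyl}but-3-en-1-yl)-2-ethenyl-6-hydroxy-4-methylidenecyclohexyl]prop-2-enoate
Product: 17 2-(trimethylsilyl)ethyl 2-[(1S,2R,4aS,8aS)-7-{[(tert-butyldiphenylsilyl)oxy]methyl}-2-hydroxy-4-methylidene-1,2,3,4,4a,5,6,8a-octahydronaphthalen-1-yl]prop-2-enoate
Conditions: Hoveyda–Grubbs second-generation catalyst (5 mol %), toluene, 70 °C
Reagents that add atoms: none
Why: Ring-closing metathesis of the vinyl group with the 1,1-disubstituted allylic-ether alkene is the only closure that gives a six-membered ring; the trans-diequatorial tethers give the trans-fused ring A, and the acrylate and the exocyclic methylene are too hindered or electron-poor to compete.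

**Step 13**
Reactants: 18 (R)-2,2-dimethyl-1,3-dioxolane-4-carbaldehyde
Product: 19 (S)-4-ethynyl-2,2-dimethyl-1,3-dioxolane
Conditions: dimethyl (1-diazo-2-oxopropyl)phosphonate, K2CO3, MeOH, 0 °C to rt
Reagents that add atoms: dimethyl (1-diazo-2-oxopropyl)phosphonate, CC(=O)C(=[N+]=[N-])P(=O)(OC)OC
Why: Ohira–Bestmann homologation turns the aldehyde into the terminal alkyne under mild carbonate conditions without racemising the α-alkoxy centre (the descriptor changes only because the priorities change).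

**Step 14**
Reactants: 19 (S)-4-ethynyl-2,2-dimethyl-1,3-dioxolane
Product: 21 2-[(4S)-2,2-dimethyl-1,3-dioxolan-4-yl]prop-2-enoic acid, via internal vinylalane 20 (not isolated)
Conditions: i-Bu2AlH, Ni(dppp)Cl2 (3 mol %), THF, 22 °C; MeLi, −78 °C; CO2; cold 1 M HCl
Reagents that add atoms: carbon dioxide, O=C=O
Why: Nickel-catalysed α-selective hydroalumination puts aluminium on the internal alkyne carbon, and carboxylation of the derived methyl ate complex gives the 2-substituted acrylic acid with the stereocentre untouched.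

**Step 15**
Reactants: 17 2-(trimethylsilyl)ethyl 2-[(1S,2R,4aS,8aS)-7-{[(tert-butyldiphenylsilyl)oxy]methyl}-2-hydroxy-4-methylidene-1,2,3,4,4a,5,6,8a-octahydronaphthalen-1-yl]prop-2-enoate; 21 2-[(4S)-2,2-dimethyl-1,3-dioxolan-4-yl]prop-2-enoic acid
Product: 22 2-(trimethylsilyl)ethyl 2-[(1S,2R,4aS,8aS)-7-{[(tert-butyldiphenylsilyl)oxy]methyl}-2-({2-[(4S)-2,2-dimethyl-1,3-dioxolan-4-yl]prop-2-enoyl}oxy)-4-methylidene-1,2,3,4,4a,5,6,8a-octahydronaphthalen-1-yl]prop-2-enoate
Conditions: DIC, DMAP (0.3 equiv), CH2Cl2, 0 °C to rt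
Reagents that add atoms: none
Why: Steglich esterification couples the equatorial secondary alcohol to the acid under neutral carbodiimide conditions with retention at every stereocentre.

**Step 16**
Reactants: 22 2-(trimethylsilyl)ethyl 2-[(1S,2R,4aS,8aS)-7-{[(tert-butyldiphenylsilyl)oxy]methyl}-2-({2-[(4S)-2,2-dimethyl-1,3-dioxolan-4-yl]prop-2-enoyl}oxy)-4-methylidene-1,2,3,4,4a,5,6,8a-octahydronaphthalen-1-yl]prop-2-enoate
Product: 24 2-[(1S,2R,4aS,8aS)-2-{[(3S)-3,4-dihydroxy-2-methylidenebutanoyl]oxy}-7-(hydroxymethyl)-4-methylidene-1,2,3,4,4a,5,6,8a-octahydronaphthalen-1-yl]prop-2-enoic acid (CNP0460913.3), via acetonide hydroxy acid 23 (not isolated)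
Conditions: TBAF–AcOH (1:1), THF, rt; then AcOH–H2O (4:1), 35 °C
Reagents that add atoms: none
Why: Buffered fluoride removes the TBDPS ether and fragments the 2-(trimethylsilyl)ethyl ester (β-elimination to ethene) and mild aqueous acetic acid then hydrolyses the acetonide, conditions under which the esters, the alkenes and all five stereocentres persist.

**Compound list**
1 | but-3-ene-1,2-diol (racemic) | C=CC(O)CO | starting material
2 | 1-[(tert-butyldiphenylsilyl)oxy]but-3-en-2-ol (racemic) | C=CC(O)CO[Si](c1ccccc1)(c1ccccc1)C(C)(C)C | intermediate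
3 | 1-[(tert-butyldiphenylsilyl)oxy]but-3-en-2-one | C=CC(=O)CO[Si](c1ccccc1)(c1ccccc1)C(C)(C)C | intermediate
4 | (S)-4-[(tert-butyldimethylsilyl)oxy]cyclopent-2-en-1-one | CC(C)(C)[Si](C)(C)O[C@H]1CC(=O)C=C1 | starting material
5 | (3S,4S)-4-[(tert-butyldimethylsilyl)oxy]-3-ethenyl-1-[(trimethylsilyl)oxy]cyclopent-1-ene | CC(C)(C)[Si](C)(C)O[C@H]1CC(O[Si](C)(C)C)=C[C@@H]1C=C | intermediate
6 | (2S,3S,4S)-4-[(tert-butyldimethylsilyl)oxy]-2-{4-[(tert-butyldiphenylsilyl)oxy]-3-oxobutyl}-3-ethenylcyclopentan-1-one | CC(C)(C)[Si](C)(C)O[C@H]1CC(=O)[C@@H](CCC(=O)CO[Si](c2ccccc2)(c2ccccc2)C(C)(C)C)[C@@H]1C=C | intermediate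
7 | tert-butyl{[(1S,2S,3S)-3-(3-{[(tert-butyldiphenylsilyl)oxy]methyl}but-3-en-1-yl)-2-ethenyl-4-methylidenecyclopentyl]oxy}dimethylsilane | CC(C)(C)[Si](C)(C)O[C@H]1CC(=C)[C@@H](CCC(=C)CO[Si](c2ccccc2)(c2ccccc2)C(C)(C)C)[C@@H]1C=C | intermediate
8 | (1S,2S,3S)-3-(3-{[(tert-butyldiphenylsilyl)oxy]methyl}but-3-en-1-yl)-2-ethenyl-4-methylidenecyclopentan-1-ol | O[C@H]1CC(=C)[C@@H](CCC(=C)CO[Si](c2ccccc2)(c2ccccc2)C(C)(C)C)[C@@H]1C=C | intermediate
9 | (2S,3S)-3-(3-{[(tert-butyldiphenylsilyl)oxy]methyl}but-3-en-1-yl)-2-ethenyl-4-methylidenecyclopentan-1-one | O=C1CC(=C)[C@@H](CCC(=C)CO[Si](c2ccccc2)(c2ccccc2)C(C)(C)C)[C@@H]1C=C | intermediate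
10 | 3-methoxyprop-1-yne | C#CCOC | starting material
11 | (3-methoxyprop-1-yn-1-yl)lithium | [Li]C#CCOC | intermediate (not isolated)
12 | dichloro(3-methoxyprop-1-yn-1-yl)cerium | Cl[Ce](Cl)C#CCOC | intermediate (not isolated)
13 | (1R,2S,3S)-3-(3-{[(tert-butyldiphenylsilyl)oxy]methyl}but-3-en-1-yl)-2-ethenyl-1-(3-methoxyprop-1-yn-1-yl)-4-methylidenecyclopentan-1-ol | COCC#C[C@@]1(O)CC(=C)[C@@H](CCC(=C)CO[Si](c2ccccc2)(c2ccccc2)C(C)(C)C)[C@@H]1C=C | intermediate
14 | (1R,2S,3S)-3-(3-{[(tert-butyldiphenylsilyl)oxy]methyl}but-3-en-1-yl)-2-ethenyl-4-methylidene-1-(propa-1,2-dien-1-yl)cyclopentan-1-ol | C=C=C[C@@]1(O)CC(=C)[C@@H](CCC(=C)CO[Si](c2ccccc2)(c2ccccc2)C(C)(C)C)[C@@H]1C=C | intermediate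
15 | 2-(trimethylsilyl)ethyl 2-[(1S,2S,3S)-3-(3-{[(tert-butyldiphenylsilyl)oxy]methyl}but-3-en-1-yl)-2-ethenyl-4-methylidene-6-oxocyclohexyl]prop-2-enoate | C=C(C(=O)OCC[Si](C)(C)C)[C@@H]1[C@@H](C=C)[C@H](CCC(=C)CO[Si](c2ccccc2)(c2ccccc2)C(C)(C)C)C(=C)CC1=O | intermediate
16 | 2-(trimethylsilyl)ethyl 2-[(1S,2S,3S,6R)-3-(3-{[(tert-butyldiphenylsilyl)oxy]methyl}but-3-en-1-yl)-2-ethenyl-6-hydroxy-4-methylidenecyclohexyl]prop-2-enoate | C=C(C(=O)OCC[Si](C)(C)C)[C@@H]1[C@@H](C=C)[C@H](CCC(=C)CO[Si](c2ccccc2)(c2ccccc2)C(C)(C)C)C(=C)C[C@H]1O | intermediate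
17 | 2-(trimethylsilyl)ethyl 2-[(1S,2R,4aS,8aS)-7-{[(tert-butyldiphenylsilyl)oxy]methyl}-2-hydroxy-4-methylidene-1,2,3,4,4a,5,6,8a-octahydronaphthalen-1-yl]prop-2-enoate | C=C(C(=O)OCC[Si](C)(C)C)[C@@H]1[C@H]2C=C(CO[Si](c3ccccc3)(c3ccccc3)C(C)(C)C)CC[C@@H]2C(=C)C[C@H]1O | intermediate
18 | (R)-2,2-dimethyl-1,3-dioxolane-4-carbaldehyde | O=C[C@H]1COC(C)(C)O1 | starting material
19 | (S)-4-ethynyl-2,2-dimethyl-1,3-dioxolane | C#C[C@H]1COC(C)(C)O1 | intermediate
20 | {1-[(4R)-2,2-dimethyl-1,3-dioxolan-4-yl]ethenyl}bis(2-methylpropyl)alumane | C=C([Al](CC(C)C)CC(C)C)[C@H]1COC(C)(C)O1 | intermediate (not isolated)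
21 | 2-[(4S)-2,2-dimethyl-1,3-dioxolan-4-yl]prop-2-enoic acid | C=C(C(=O)O)[C@H]1COC(C)(C)O1 | intermediate
22 | 2-(trimethylsilyl)ethyl 2-[(1S,2R,4aS,8aS)-7-{[(tert-butyldiphenylsilyl)oxy]methyl}-2-({2-[(4S)-2,2-dimethyl-1,3-dioxolan-4-yl]prop-2-enoyl}oxy)-4-methylidene-1,2,3,4,4a,5,6,8a-octahydronaphthalen-1-yl]prop-2-enoate | C=C(C(=O)OCC[Si](C)(C)C)[C@@H]1[C@H]2C=C(CO[Si](c3ccccc3)(c3ccccc3)C(C)(C)C)CC[C@@H]2C(=C)C[C@H]1OC(=O)C(=C)[C@H]4COC(C)(C)O4 | intermediate
23 | 2-[(1S,2R,4aS,8aS)-2-({2-[(4S)-2,2-dimethyl-1,3-dioxolan-4-yl]prop-2-enoyl}oxy)-7-(hydroxymethyl)-4-methylidene-1,2,3,4,4a,5,6,8a-octahydronaphthalen-1-yl]prop-2-enoic acid | C=C(C(=O)O)[C@@H]1[C@H]2C=C(CO)CC[C@@H]2C(=C)C[C@H]1OC(=O)C(=C)[C@H]3COC(C)(C)O3 | intermediate (not isolated)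
24 | 2-[(1S,2R,4aS,8aS)-2-{[(3S)-3,4-dihydroxy-2-methylidenebutanoyl]oxy}-7-(hydroxymethyl)-4-methylidene-1,2,3,4,4a,5,6,8a-octahydronaphthalen-1-yl]prop-2-enoic acid | C=C(C(=O)O)[C@@H]1[C@H]2C=C(CO)CC[C@@H]2C(=C)C[C@H]1OC(=O)C(=C)[C@H](O)CO | target

**Step count**
Total step count: 16.
Longest linear sequence: 13 steps (1 → 2 → 3 → 6 → 7 → 8 → 9 → 13 → 14 → 15 → 16 → 17 → 22 → 24).

**Steps most likely to fail**

Step 4 (Mukaiyama–Michael addition). The vinyl ketone 3 may polymerise or react 1,2 under TiCl4. The fallback sets out from 5 and comes back at 7. Hydroxymethylate 5 with aqueous formaldehyde and Yb(OTf)3 (aqueous Mukaiyama aldol) to (2R,3S,4S)-4-[(tert-butyldimethylsilyl)oxy]-3-ethenyl-2-(hydroxymethyl)cyclopentan-1-one F1. Dehydrate it with MsCl and Et3N to (3S,4S)-4-[(tert-butyldimethylsilyl)oxy]-3-ethenyl-2-methylidenecyclopentan-1-one F2. Add tert-butyl({2-[(trimethylsilyl)methyl]prop-2-en-1-yl}oxy)diphenylsilane F3, made from bought 2-[(trimethylsilyl)methyl]prop-2-en-1-ol and TBDPSCl. This is a Hosomi–Sakurai conjugate allylation under TiCl4, and protonation gives the trans ketone (2S,3S,4S)-4-[(tert-butyldimethylsilyl)oxy]-2-(3-{[(tert-butyldiphenylsilyl)oxy]methyl}but-3-en-1-yl)-3-ethenylcyclopentan-1-one F4. Methylenate its single ketone under the conditions of step 5 to reach 7.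

Step 8 (acetylide addition). Ketone 9 is β,γ-unsaturated on both sides and may enolise or isomerise. The fallback sets out from 9 and comes back at 14. A Barbier reaction of 9 with 3-bromo-1-(trimethylsilyl)prop-1-yne and indium powder in aqueous THF is non-basic and γ-selective. It gives (1R,2S,3S)-3-(3-{[(tert-butyldiphenylsilyl)oxy]methyl}but-3-en-1-yl)-2-ethenyl-4-methylidene-1-[1-(trimethylsilyl)propa-1,2-dien-1-yl]cyclopentan-1-ol F5. Hydroxyl-assisted protodesilylation (catalytic KOt-Bu, wet DMSO) then gives 14, so that 13 and step 9 are bypassed.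

Step 10 (the new ring expansion). A five-to-six shift has little strain release, and O-attack or migration of C3 may intervene. The fallback sets out from 14 and comes back at 15 and uses known reaction types only. N-Iodosuccinimide in CH2Cl2 at −20 °C triggers the halonium-induced semipinacol ring expansion of the α-allenol. This gives (2R,3S,4S)-4-(3-{[(tert-butyldiphenylsilyl)oxy]methyl}but-3-en-1-yl)-3-ethenyl-2-(1-iodoethenyl)-5-methylidenecyclohexan-1-one F6. Alkoxycarbonylation of the vinyl iodide with Pd(PPh3)4, CO (1 atm), 2-(trimethylsilyl)ethanol and Et3N then gives 15.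

**Further compounds**
F1 | step 4 | (2R,3S,4S)-4-[(tert-butyldimethylsilyl)oxy]-3-ethenyl-2-(hydroxymethyl)cyclopentan-1-one | CC(C)(C)[Si](C)(C)O[C@H]1CC(=O)[C@@H](CO)[C@@H]1C=C
F2 | step 4 | (3S,4S)-4-[(tert-butyldimethylsilyl)oxy]-3-ethenyl-2-methylidenecyclopentan-1-one | CC(C)(C)[Si](C)(C)O[C@H]1CC(=O)C(=C)[C@@H]1C=C
F3 | step 4 | tert-butyl({2-[(trimethylsilyl)methyl]prop-2-en-1-yl}oxy)diphenylsilane | C=C(C[Si](C)(C)C)CO[Si](c1ccccc1)(c1ccccc1)C(C)(C)C
F4 | step 4 | (2S,3S,4S)-4-[(tert-butyldimethylsilyl)oxy]-2-(3-{[(tert-butyldiphenylsilyl)oxy]methyl}but-3-en-1-yl)-3-ethenylcyclopentan-1-one | CC(C)(C)[Si](C)(C)O[C@H]1CC(=O)[C@@H](CCC(=C)CO[Si](c2ccccc2)(c2ccccc2)C(C)(C)C)[C@@H]1C=C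
F5 | step 8 | (1R,2S,3S)-3-(3-{[(tert-butyldiphenylsilyl)oxy]methyl}but-3-en-1-yl)-2-ethenyl-4-methylidene-1-[1-(trimethylsilyl)propa-1,2-dien-1-yl]cyclopentan-1-ol | C=C=C([Si](C)(C)C)[C@@]1(O)CC(=C)[C@@H](CCC(=C)CO[Si](c2ccccc2)(c2ccccc2)C(C)(C)C)[C@@H]1C=C
F6 | step 10 | (2R,3S,4S)-4-(3-{[(tert-butyldiphenylsilyl)oxy]methyl}but-3-en-1-yl)-3-ethenyl-2-(1-iodoethenyl)-5-methylidenecyclohexan-1-one | C=C(I)[C@@H]1[C@@H](C=C)[C@H](CCC(=C)CO[Si](c2ccccc2)(c2ccccc2)C(C)(C)C)C(=C)CC1=O
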